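The runs were generated by integration on assumed constants, and the scatter is random.

- Z was the molecule I followed through this flask: it could go straight to L, or by way of X to E.

all flasks: Z 0.34 M
- larch: D 0.48 M; run made earlier
- alder: D 0.75 M; run made earlier
- flask: D 0.340 M; time 4.0 h

| run | time / h | E / % | L / % |
|---|---|---|---|
| larch | 0.333 | 16.2 | 8.7 |
| larch | 0.500 | 21.3 | 11.6 |
| larch | 0.667 | 25.5 | 13.1 |
| larch | 1.00 | 33.5 | 16.4 |
| larch | 1.50 | 42.5 | 20.5 |
| larch | 2.50 | 54.3 | 24.8 |
| larch | 4.00 | 62.2 | 27.8 |
| alder | 0.200 | 10.9 | 6.8 |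
| alder | 0.667 | 24.3 | 12.9 |
| alder | 1.00 | 32.6 | 16.5 |
| alder | 1.50 | 41.4 | 20.3 |
| alder | 2.50 | 52.9 | 25.1 |
| alder | 3.00 | 56.8 | 26.1 |
| alder | 4.00 | 61.1 | 28.6 |

(scatter of a reading: 0.3 percentage points)

- percent here means Z units held: one G counts as two
- steps that have been proposed: Z -> X; Z -> L; X -> E; D + X <-> Q; Z + X -> G; Z <-> J

1. share of E in E plus L at 1.0 min
2. share of E in E plus L at 4.0 h

- The latest larch reading stood at 2.24 E per L, which I took as my late ratio. The first larch reading, at 0.333 h, stood at 1.86.
- I read that shortfall as a delay: L comes straight from Z, while E comes later, by way of X. The waiting time, the elapsed time multiplied by the fractional shortfall from the late ratio, came to 3.35 min. It is a reading and carries the scatter of the readings.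
- First instants: 1.0 min is shorter than the waiting time, so I expected L to lead E in this flask. I reckoned E per L as the late ratio times the elapsed time over 2 waiting times, which gave a share of 25.0%.
- Middle: with the waiting time passed, the delay counted for less, and larch read 2.04 E per L at 1.00 h.
- End: this flask holds less D than larch, and the latest alder share read 68.1%, so I stayed with the latest larch share, 69.1%.
- The forecast gave 25% and 69.5%, the later figure above mine, saying “E should therefore lag strongly”.
- This flask gave 25.8% at 1.0 min and 69.0% at 4.0 h.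

    Z → X (k = 0.0775 min⁻¹)
    Z → L (k = 0.0334 min⁻¹)
    X → E (k = 0.299 min⁻¹)
    D + X ⇌ Q (K = 7.26 L mol⁻¹, k = 0.0701 L mol⁻¹ min⁻¹)
    Z + X → G (k = 0.294 L mol⁻¹ min⁻¹)
    Z ⇌ J (K = 7.49, k = 0.824 min⁻¹)

- The half-life of X by X to E alone was 2.3 min, longer than 1.0 min. It was far shorter than the 0.48 h of D + X to Q, forward step alone, at the charged amounts. My early rule, with the waiting time, put equal E and L at 0.0499 h, and this flask reached that point at 0.0536 h. The neighbour charged with 0.085 M of Z, a quarter of this flask's charge, stands against my 25.0% with 26.1% at 1.0 min.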